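The earlier runs and the new flask are calculated on assumed constants; scatter was added.

With the small charge of the blue run, 0.67 equiv of Z, G plus twice J read 67.4 % of the L charged at 3.00 min, about the charge itself, so there Z was the limiting reagent.

| setting | teal | blue | flask |
|---|---|---|---|
| L | 0.80 M | 0.80 M | 0.80 M |
| Z | 1 equiv | 0.67 equiv | 1.00 equiv |
| remark | the very flask that is asked about, followed so far | run made earlier |  |
| time |  |  | 3.0 min |

teal run (percent of the L charged)

| time / s | G / % | J / % |
|---|---|---|
| 25.0 | 52.8 | 10.3 |
| 50.0 | 67.5 | 11.1 |
| 60.0 | 74.0 | 8.0 |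
| 90.0 | 80.9 | 6.0 |

blue run (percent of the L charged)

| time / min | G / % | J / % |
|---|---|---|
| 0.417 | 44.1 | 3.4 |
| 1.00 | 59.2 | 2.7 |
| 2.00 | 64.7 | 0.9 |
| 3.00 | 66.4 | 0.5 |

(standard deviation of a reading: 1 percentage point)

- what is said of J includes D
- reactions considered so far: L + Z -> G; Z + J <-> D; Z + G <-> J

1. equivalents of Z to L, everything else as given, that leave most G at 3.0 min
2. the amount of G then, in percent of the L charged
3. the amount of G with the amounts as given

I turned the question round: what would have to hold for G in the teal flask, at 1.00 equiv, to stop at its charge too? With equal charges, and J set aside, the reciprocal of [L] climbs in a straight line, so I replaced the curve by one mean constant. At 90.0 s the teal readings left 13.1 % as L, which gives 0.0921 M⁻¹ s⁻¹. The count N, this mean constant times the starting [L] times the time, is 13.3 at 3.0 min, and the share of L left is one part in one plus N, 7.01 %. To bring that share within 1 percentage point, N would have to be near 100, so the teal flask stands far from that. The first reading gives 0.0855 M⁻¹ s⁻¹ and a share of 7.51 %, so choosing that reading instead of the mean moves the share by 0.5 points. For the blue run, N scaled by the fractional excess of L is 4.38, and by this reckoning Z against L stood at 1.25 % of its charged ratio at 3.00 min. For the teal flask at 3.0 min, my reckoning put G between 87.0 %, with J held at its last reading, and 93.0 %, with J left out.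

The forecast gave 90 % (87.5 % to 92.5 %) as charged and 91.5 % at 1.07 equiv, adding “The optimum is flat”.

The flask gives 88.9 % as charged and 90.2 % at 1.10 equiv.

    L + Z → G (k = 0.128 M⁻¹ s⁻¹)
    Z + J ⇌ D, settled at all times (K = 3.79 M⁻¹)
    Z + G ⇌ J (K = 0.690 M⁻¹, k = 0.332 M⁻¹ s⁻¹)

At 3.00 min, L stands at 8.2 % against my 7.01 %. N scaled to 30.0 min gives a share of 0.746 %, and L stands there at 0.854 %. For a neighbour flask with 0.400 equiv of Z, N scaled by the excess is 7.96, so G should stop at the charge, 40.0 %, with 0.0209 % of the Z charge left. The computed flask has G at 40.0 % and Z at 0.0065 % of its charge.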